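The runs were generated by integration from invented constants; the scatter is artificial.

The easy slip on this flask is to take the first slope of the larch run for its rate. On a logarithmic scale, free monomer in larch falls at 0.940 d⁻¹ up to 0.625 d, then at 0.613 d⁻¹ up to 2.50 d. We read that knee as living ends dropping from 20 mM to 12.0 mM, each transfer agent removing one. With the ends held, the fall is pseudo-first-order. The later slope, a reading with its scatter, means larch needs 3.75 d for free monomer to fall by one power of ten.

common to all: free monomer 0.80 M
- larch: transfer agent 8 mM; initiator 20 mM; run made earlier
- ash: transfer agent 8 mM; initiator 80 mM; run made earlier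
- flask: transfer agent 8.00 mM; initiator 40 mM; time 2.0 d

| run | time / d | monomer in chains / % | free monomer / % |
|---|---|---|---|
| larch | 0.125 | 4 | 96 |
| larch | 0.333 | 22 | 78 |
| larch | 0.625 | 38 | 60 |
| larch | 1.04 | 50 | 50 |
| larch | 1.67 | 66 | 33 |
| larch | 2.08 | 73 | 29 |
| larch | 2.50 | 80 | 19 |
| ash | 0.125 | 27 | 77 |
| ash | 0.333 | 63 | 36 |
| ash | 0.625 | 89 | 18 |
| ash | 1.04 | 96 | 5 |
| ash | 1.67 | 101 | 0 |
| ash | 2.08 | 99 | 1 |
| ash | 2.50 | 100 | 1 |

(each reading ± 2 percentage points)

- the average divides the monomer in chains by the number of chains begun, living and dead together
- steps thought possible: free monomer + initiator -> living end + monomer in chains; living end + transfer agent -> dead chain; monomer in chains -> over-reaction product; free monomer + living end -> monomer in chains + living end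
- the earlier runs do not show the number of chains; that part of a forecast is a guess

* average number of monomer units in a chain (chains begun, living or dead) at 2.0 d
* part of the free monomer that has reacted at 2.0 d

We take this span to shrink in proportion as living ends grow. The flask's curve therefore steepens while ends form, with the transfer agent removing some of them meanwhile. It bends at the knee, when 8.00 mM of ends have been removed, and runs straight on 32.0 mM of ends. There the decade time, the span for one power of ten at fixed ends, is 1.41 d. Setting the steeper early stretch against the lag, we draw this line from the start. Free monomer then crosses monomer in chains near 0.424 d. By 2.0 d it has fallen 1.42 powers of ten, leaving 3.80 %. So 96.2 % has reacted, and with 40 mM of chains begun, a guess, the average is 19.2, under a level of 20.0.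

The forecast says 19 and 95 %, adding “The chain count is assumed, not observed.” The flask gives 19.0 and 95.6 %.

    free monomer + initiator → living end + monomer in chains (k = 0.0110 M⁻¹ min⁻¹)
    living end + transfer agent → dead chain (kL = 0.0970 M⁻¹ min⁻¹)
    monomer in chains → over-reaction product (k = 2.80 × 10⁻⁶ min⁻¹)
    free monomer + living end → monomer in chains + living end, rate k4*[living end]*[free monomer] (k = 0.0340 M⁻¹ min⁻¹)

In the flask at 2.00 d, the half-life of free monomer by chain growth, 0.44 d, is a decade time of 1.46 d against our 1.41 d, and it is short against 2.0 d, while monomer in chains has a half-life of 170 d by over-reaction, and 4.41 % free monomer stands beside 95.0 % monomer in chains. The neighbouring flask charged with 0.20 M of free monomer holds 0.0284 M of living ends at 2.00 d, which makes its decade time 1.59 d and leaves 5.52 % by our count, and it holds 6.97 %.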